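The earlier runs and the new flask are simulated for substances that don't exist; the scatter is artificial.

In a one-step world G and J meet at a rate proportional to G times J, and the share of G turned climbs an opening line that bends as G, the limiting reagent, thins. I put that rule of thumb to these flasks.

| flask | G | J | time |
|---|---|---|---|
| ochre | 0.600 M | 1.50 M |  |
| amber | 0.600 M | 0.750 M |  |
| teal | 0.900 M | 1.50 M |  |
| blue | 0.300 M | 0.490 M | 32 min |

- ochre run (time / min: [X] / M): 1.3: 0.028; 2.4: 0.042; 4.6: 0.079; 8.8: 0.134; 17: 0.196; 32: 0.237
- amber run (time / min: [X] / M): 1.3: 0.018; 2.4: 0.028; 4.6: 0.060; 8.8: 0.101; 17: 0.150; 32: 0.196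
- teal run (time / min: [X] / M): 1.3: 0.036; 2.4: 0.056; 4.6: 0.102; 8.8: 0.169; 17: 0.249; 32: 0.278

(standard deviation of a reading: 0.003 M)

- Overall: G + J -> X.
- Constant volume, constant temperature.
- What is held in complexes is read along with the free species.
- An order is taken over about fifteen percent of the charge, up and down.

1. how the opening rate goes with [G] round the charge of the ochre run: the exponent of the rate at two percent of G gone to X (one fixed amount of X, the same in the runs compared)
2. how the opening rate goes with [J] round the charge of the ochre run: the exponent of the rate at two percent of G gone to X
3. X in the blue run at 32 min, as a share of the G charged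

As the opening rate I take the chord from zero to 4.6 min. The one-step rule wants ochre at twice amber there, but ochre's reading stands 1.32 times amber's. Teal stands 1.29 times ochre's, on a G ratio of 1.50. So my chords give exponents of 0.630 in G and 0.397 in J.

The line has a border too. Ochre's opening line reaches its share of 32 min after 13.8 min, less than the clock shows. I carry this crossing time, the share read at 32 min over the opening share per minute. Amber gives 15.0 min and teal 12.5 min, so from amber to teal the crossing shortens by 2.50 min over 0.0820 M more X read.

My exponents scale blue's opening share to 0.0237 min⁻¹. Carrying that straight line from amber and teal down to blue, I get a crossing of 17.2 min and so a share of 40.9%, an X lower than amber's last reading.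

The forecast puts the exponents at 0.7 and 0.5, higher than my chords. Counting opening-rate minutes, it says “blue, with less X, should manage about 16” and lands at 35%, a lower share than mine.

The flask gives blue 38.0% at 32 min, with exponents of 0.68 in G and 0.53 in J, so the forecast stands within its margins. Its steps are these:

    G + J ⇌ X + E (0.5148 M⁻¹ min⁻¹, 0.2058 M⁻¹ min⁻¹)
    2 J ⇌ J2, settled at all times (45.20 M⁻¹)
    2 G ⇌ G2, settled at all times (1.750 M⁻¹)

Blue's share over my opening share makes its crossing 16.0 min, shorter than the 17.2 min I reckoned. Teal's crossing on its chord stands at 12.5 min, shorter than blue's.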